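## Structural features

The target is a 2-aryl-3-(hydroxymethyl)-2,3-dihydrobenzofuran (a 4',7-epoxy-8,3'-neolignan). Ring A is a 3,4,5-trimethoxyphenyl group on C7; ring B is the benzo ring, with OMe on C5' and an (E)-3-hydroxyprop-1-enyl chain on C1'; ring C (O, C7, C8, C3', C4') is the dihydrofuran that joins them. In benzofuran numbering C7 = C2, C8 = C3, C3' = C3a, C4' = C7a, C5' = C7 and C1' = C5. The only stereocentres, C7 (R) and C8 (S), are adjacent, both benzylic and trans: a check of the line notation puts ring A and the C9 carbinol on opposite faces of ring C. Trans is the thermodynamically preferred arrangement, so relative configuration is the easy part. The real difficulty is absolute control at C7, which has no neighbouring group to direct a reagent. Fragile features are the C7–O4' benzylic ether next to an electron-rich arene (ionisation by acid, hydrogenolysis, dehydrogenation to the benzofuran) and the cinnamyl alcohol (acid, oxidants, hydrogenation), which is therefore made last. A C9 aldehyde would be epimerisable at C8 and could expel the C4' phenoxide by E1cB. The key step uses the fact that C7 and C8 are the former C2=C3 enol-ether bond of a 7-methoxybenzofuran: ring A can be added to C7 and the one-carbon C9 unit to C8 across this bond, and C8, benzylic to ring B, can hold palladium as an η3-benzyl complex until the carbon nucleophile arrives.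

## Logic of the disconnections

15 ⇒ 14. No skeletal bond is cut; the C9' carbinol is taken back to a methyl ester. The cinnamyl alcohol is the most sensitive group in 15 and is best unveiled last, whereas 14 is a stable conjugated ester. The forward step must deliver hydride 1,2 to the ester without reducing C7'=C8' or cleaving the C7–O4' ether, with the C9 hydroxyl free.

14 ⇒ 12 (through 13). The C7'=C8' bond is cut, removing C8' and C9' as a stabilised phosphorus ylide and leaving the C7' aldehyde 13. Because 13 is made from the benzylic alcohol of 12 in the same flask, the three-carbon chain simplifies to a hydroxymethyl group on ring B. The forward step needs an oxidant that distinguishes the benzylic C7' alcohol from the aliphatic C9 alcohol, and an olefination that gives only the E alkene.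

12 ⇒ 11. No skeletal bond is cut. C9 and C7' are both taken to the carboxyl level (acid at C9, methyl ester at C7'), so one hydride reagent creates both carbinols and the two carbons need no earlier differentiation. The demand is that C8, now α to a carboxyl group and β to the C4' aryloxy group, neither epimerises nor triggers ring opening.

11 ⇒ 9 (through 10). The C9–N bond is the one changed: the C9 carboxyl is the oxidised form of a nitromethyl group. This makes the key step possible, because the nitronate of 8 is a soft one-carbon nucleophile suited to capture of a benzyl palladium. The forward conversion must be oxidative and mild, must spare rings A and B, and must leave C8 untouched. Going to the acid and not the aldehyde removes the most epimerisable intermediate from the route.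

9 ⇒ 5 + 7 + 8. The cuts are C7–C1 (ring C to ring A) and C8–C9. Both bonds sit on C7 and C8, which in 5 form the C2=C3 bond of the furan ring. Cutting here removes both stereocentres and both appended groups at once and leaves three achiral pieces: a flat heteroarene, an aryl electrophile and a one-carbon pronucleophile. The forward step must control regiochemistry (aryl to C7, nucleophile to C8), chemoselectivity (three-component union faster than direct coupling of 7 with 8 and faster than rearomatisation), relative configuration (trans) and absolute configuration (R at C7).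

5 ⇒ 3 (through 4). The C8–C3' bond (C3–C3a of the benzofuran) is cut, opening the furan ring to an aryl ether that carries a masked aldehyde. The forward step is an acid-mediated ring closure onto the only free position ortho to the ether oxygen, then loss of ethanol from 4. It must succeed on a ring deactivated by the C1' ester.

3 ⇒ 1 + 2. The O4'–C7 ether bond is cut to a phenol and a primary alkyl bromide, both commercial. The demand is clean SN2 O-alkylation at a slow, β,β-dialkoxy primary carbon without ester hydrolysis.

7 ⇒ 6. The aryl O–S bond is cut. A sulfonate is chosen over a halide because a non-coordinating counter-ion keeps the aryl palladium cationic, which the insertion needs. One routine sulfonylation suffices.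

## Other disconnections considered

Alternative 1: The cut runs through ring B, at C2'–C3' and C1'–C6', so the aromatic ring is made last. Forward, the dienyne A1 would undergo an intramolecular Diels–Alder reaction and DDQ added afterwards would aromatise the adduct to the tricyclic siloxane A2. A1 is a trans-2-aryl-2,3-dihydrofuran whose C4' carries a 1-methoxyvinyl group (the diene C3'=C4'–C5'=C6') and whose C9 oxygen is linked through a diisopropylsilyl group to methyl propiolate.
- In its favour: the tether fixes the orientation of the dienophile, so the ester must end on C1' and silicon on C2'. The reaction type is conventional. A2 carries the same C1' ester as 9, so the end games would converge.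
- Against it here: the key step creates neither stereocentre. C7 and C8 must already be present in A1, a non-aromatic, acid-labile bis(enol ether) whose enantioselective synthesis is harder than the target itself. DDQ threatens the C7–H of a 2-aryl-dihydrobenzofuran (dehydrogenation to the benzofuran). The C2'–Si bond must then be cleaved before the same four-step side-chain elaboration.
- Comparison: on predictability of the key step this alternative is the better one (a thermal pericyclic reaction against an unproven catalytic cascade). On structure the chosen plan is better matched, because ring B is bought ready-made in 1 and the strategic step is spent on the stereodiad. On step economy the chosen plan (eight steps) is clearly shorter, since A1 alone would need more steps than the whole route to 15.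

Alternative 2: The cut is C7–C8. The aryldiazoacetate A3, a ring B arylacetic ester with the 3,4,5-trimethoxybenzyl ether on O4', would give a carbene at C8 with Rh2(S-PTTL)4 (dirhodium tetrakis[N-phthaloyl-(S)-tert-leucinate], divalent rhodium). 1,5-Insertion into the benzylic C7–H closes ring C, and NaOMe added to the same flask would equilibrate C8 to the trans ester A4.
- In its favour: ring closure and both stereocentres come in one flask. Insertion is favoured at an electron-rich benzylic ether C–H, which ring A provides. The reaction class is established for 2-aryl-2,3-dihydrobenzofuran-3-carboxylates with catalyst control at C7, so on precedent this alternative is the better one. The end game from A4 is also shorter than that from 9: Heck reaction of the bromide with methyl acrylate, then one hydride reduction of both esters (two steps against four).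
- Against it here: A3 needs a ring B arylacetate with the right bromine and oxygen pattern, O-benzylation and diazo transfer, about five steps with an energetic intermediate. Oxonium ylide formation at the ether or C5' methoxy oxygen and carbene attack on ring A compete with insertion. A palladium step must be run late on a molecule with an epimerisable ester.
- Comparison: A4 arises by an intramolecular, concerted insertion in which the catalyst differentiates two enantiotopic C7 hydrogens. Compound 9 arises by an intermolecular insertion in which the ligand differentiates the two faces of a flat heteroarene, an intrinsically harder recognition problem. Overall step counts are about equal (eight or nine): the chosen plan is shorter before the key step, this alternative after it. The chosen plan avoids diazo chemistry and uses cheaper starting materials.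

Alternative 3: The cuts are C7–C8 and C7–O4', a [4+1] assembly of ring C. Cs2CO3 would eliminate sulfinate from the sulfone A5 to give an ortho-quinone methide (C3'=C8, silyloxymethyl on C8) and would deprotonate the chiral benzylsulfonium salt A6. The ylide carbon (C7) adds to C8 and the phenoxide then displaces the sulfide at C7 to give A7.
- In its favour: a convergent union of two fragments forms the ring and both stereocentres. The trans relationship follows from anti-periplanar SN2 closure of the betaine. C9 arrives at the alcohol oxidation level, so no nitro-to-carboxyl conversion or reduction is needed, which is better than the chosen plan. The reaction type is known, which lowers the risk.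
- Against it here: the chiral sulfide is stoichiometric, though recoverable. Enantioselectivity depends on the ylide discriminating the faces of a transient, planar quinone methide that bears an alkyl substituent with β-hydrogens and can tautomerise to the ortho-hydroxystyrene. A5 needs several steps from a brominated salicylaldehyde and A6 two. The bromide must still be converted into the side chain (Heck reaction, reduction, desilylation).
- Comparison: in convergence the two plans are equal. This alternative builds ring C from acyclic precursors, whereas the chosen plan keeps the ring and dearomatises it. The chosen plan is catalytic in the chiral element and shorter overall (eight steps against roughly ten). This alternative has the more secure key step and a slightly shorter end game (three steps against four).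

Key step: step 4

**Remarks on the chemistry**

- Assumption: the R sense of induction at C7 with (R)-BINAP is taken from the arylation of 2,3-dihydrofuran with the same ligand, where the priorities at the new centre are the same. If the insertion favoured the other face, (S)-BINAP would be used with nothing else changed.
- The structures of 5, 7, 8 and 9 were checked atom by atom against the target and need no correction.
- Compound 5 is kept as the methyl ester. At C1' an acrylate would itself undergo Heck arylation, an aldehyde would undergo a Henry reaction with the nitronate, and a halide would add to palladium.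
- The design improvement is made after the key step: C9 is taken to the carboxylic acid and not to the aldehyde, and oxidation and olefination at C7' are run in one flask.
- With the spatial arrangement unchanged, C8 (C3 of the benzofuran) is S in 9, 10, 12, 13, 14 and 15 but R in 11, because a carboxyl group outranks C7.

## Steps

Step 1
Reactants: 1 methyl vanillate; 2 bromoacetaldehyde diethyl acetal
Product: 3 methyl 4-(2,2-diethoxyethoxy)-3-methoxybenzoate
Conditions: K2CO3, KI (cat.), DMF, 100 °C
Reagents that add atoms: none
Why: Williamson ether synthesis; the phenoxide displaces the primary bromide by SN2, with iodide catalysis (Finkelstein exchange) and heat compensating for the slow β,β-dialkoxy electrophile, and the aryl ester is stable to carbonate in dry DMF.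

Step 2
Reactants: 3 methyl 4-(2,2-diethoxyethoxy)-3-methoxybenzoate
Product: 5 methyl 7-methoxybenzofuran-5-carboxylate, via 3-ethoxy-2,3-dihydrobenzofuran ester 4 (not isolated)
Conditions: Amberlyst 15 (sulfonic acid resin), PhCl, 120 °C, EtOH distilled off
Reagents that add atoms: none
Why: Acid-catalysed cyclodehydration: the oxocarbenium ion from the acetal alkylates the ring in an intramolecular Friedel–Crafts reaction and 4 then loses ethanol to aromatise. Only one position ortho to the ether oxygen is free, so a single regioisomer can form, and that position is only meta to the ester.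

Step 3
Reactants: 6 3,4,5-trimethoxyphenol
Product: 7 3,4,5-trimethoxyphenyl trifluoromethanesulfonate
Conditions: Tf2O, pyridine, CH2Cl2, 0 °C
Reagents that add atoms: trifluoromethanesulfonic anhydride, O=S(=O)(OS(=O)(=O)C(F)(F)F)C(F)(F)F
Why: Routine O-sulfonylation of a phenol with pyridine as base and acyl-transfer catalyst; no stereochemistry is involved.

Step 4
Reactants: 5 methyl 7-methoxybenzofuran-5-carboxylate; 7 3,4,5-trimethoxyphenyl trifluoromethanesulfonate; 8 nitromethane
Product: 9 methyl (2R,3S)-7-methoxy-3-(nitromethyl)-2-(3,4,5-trimethoxyphenyl)-2,3-dihydrobenzofuran-5-carboxylate (trans)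
Conditions: Pd2(dba)3 (2.5 mol %), (R)-BINAP (6 mol %), Cs2CO3 (1.5 equiv), MeNO2 (10 equiv), 4 Å MS, 1,4-dioxane, 60 °C
Reagents that add atoms: none
Why: Proposed new method: oxidative addition of zerovalent palladium to 7 gives a cationic aryl–Pd(BINAP) complex that coordinates the enol-ether-like C7=C8 bond of 5 and inserts syn, aryl to the oxygen-bearing C7 as in cationic Heck arylation of cyclic enol ethers, leaving palladium on C8 as an η3-benzyl complex spanning C8, C3' and an ortho carbon of ring B. The only β-hydrogen, C7–H, is anti to palladium, so β-hydride elimination is blocked and the complex can be attacked on the face opposite the metal by the nitronate of 8 in the manner of a Tsuji–Trost alkylation; attack at C8 rather than at a ring carbon restores the aromaticity of ring B and releases zerovalent palladium. The closest known reaction types are the asymmetric intermolecular Heck arylation of 2,3-dihydrofuran with aryl triflates, intramolecular dearomative Heck/anion-capture cascades of benzofurans and indoles, and nitronate alkylation of π-allyl and π-benzyl palladium; their intermolecular three-component union on a benzofuran is the new element. No ring is closed; the furan ring is only dearomatised. C7 is set by the chiral bisphosphine, which selects the enantiotopic face of the C7=C8 bond in the insertion, and C8 is set by the syn-insertion/anti-capture sequence, which places C1 and C9 trans. Three selectivities are needed: insertion before direct aryl–nitronate coupling (a chelating bisphosphine disfavours C–C reductive elimination from an aryl palladium nitronate, and the sparingly soluble base keeps the nitronate concentration low so the cationic complex stays open to the alkene), capture before base-induced loss of C7–H to the 2-arylbenzofuran (a soft, unhindered carbon nucleophile in tenfold excess), and mono-alkylation (the excess of 8 outcompetes the nitronate of 9). The C1' ester makes the benzyl palladium more electrophilic and is inert to every component.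

Step 5
Reactants: 9 methyl (2R,3S)-7-methoxy-3-(nitromethyl)-2-(3,4,5-trimethoxyphenyl)-2,3-dihydrobenzofuran-5-carboxylate
Product: 11 (2R,3R)-7-methoxy-5-(methoxycarbonyl)-2-(3,4,5-trimethoxyphenyl)-2,3-dihydrobenzofuran-3-carboxylic acid (trans), via nitrolic acid 10 (not isolated)
Conditions: NaNO2 (3 equiv), AcOH (10 equiv), DMSO, 35 °C
Reagents that add atoms: sodium nitrite, [Na+].[O-]N=O; water, O
Why: Nitrite-mediated oxidative Nef-type conversion of a primary nitroalkane: C-nitrosation gives nitrolic acid 10, which loses nitrite to a nitrile oxide that is hydrated to the hydroxamic acid and nitrosated again to release N2O and the acid. The weakly acidic medium near room temperature is the kind known to preserve an aryl-bearing stereocentre next to the nitromethyl carbon, and the acid (unlike a C9 aldehyde) is not prone to epimerisation at C8 or E1cB loss of the C4' phenoxide.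

Step 6
Reactants: 11 (2R,3R)-7-methoxy-5-(methoxycarbonyl)-2-(3,4,5-trimethoxyphenyl)-2,3-dihydrobenzofuran-3-carboxylic acid
Product: 12 [(2R,3S)-7-methoxy-2-(3,4,5-trimethoxyphenyl)-2,3-dihydrobenzofuran-3,5-diyl]dimethanol
Conditions: LiAlH4 (4 equiv), THF, 0 °C to reflux; aq. NaOH work-up
Reagents that add atoms: none
Why: LiAlH4 reduces the lithium carboxylate and the aryl ester to the two primary alcohols in one operation; the carboxylate is not enolised under these conditions, so C8 keeps its configuration and C7 is untouched.

Step 7
Reactants: 12 [(2R,3S)-7-methoxy-2-(3,4,5-trimethoxyphenyl)-2,3-dihydrobenzofuran-3,5-diyl]dimethanol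
Product: 14 methyl (E)-3-[(2R,3S)-3-(hydroxymethyl)-7-methoxy-2-(3,4,5-trimethoxyphenyl)-2,3-dihydrobenzofuran-5-yl]prop-2-enoate, via benzylic aldehyde 13 (not isolated)
Conditions: MnO2 (10 equiv), Ph3P=CHCO2Me (1.3 equiv), CH2Cl2, rt
Reagents that add atoms: methyl (triphenylphosphoranylidene)acetate, COC(=O)C=P(c1ccccc1)(c1ccccc1)c1ccccc1
Why: Tandem oxidation–Wittig reaction: activated MnO2 oxidises only the benzylic C7' alcohol and leaves the unactivated C9 alcohol, and aldehyde 13 is trapped as it forms by the stabilised ylide, which gives the E enoate.

Step 8
Reactants: 14 methyl (E)-3-[(2R,3S)-3-(hydroxymethyl)-7-methoxy-2-(3,4,5-trimethoxyphenyl)-2,3-dihydrobenzofuran-5-yl]prop-2-enoate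
Product: 15 (7R,8S,7'E)-3,4,5,5'-tetramethoxy-4',7-epoxy-8,3'-neolign-7'-ene-9,9'-diol (target)
Conditions: iBu2AlH (DIBAL-H, 4 equiv), CH2Cl2, −78 °C; aq. KNaC4H4O6
Reagents that add atoms: none
Why: iBu2AlH at low temperature reduces the conjugated ester 1,2 to the allylic alcohol without touching C7'=C8' or the benzylic ether; the first equivalent is consumed by the free C9 hydroxyl, and the neutral tartrate work-up protects the acid-sensitive cinnamyl alcohol.

## Compound list

1 | methyl vanillate (methyl 4-hydroxy-3-methoxybenzoate) | COC(=O)c1ccc(O)c(OC)c1 | starting material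
2 | bromoacetaldehyde diethyl acetal (2-bromo-1,1-diethoxyethane) | CCOC(CBr)OCC | starting material
3 | methyl 4-(2,2-diethoxyethoxy)-3-methoxybenzoate | CCOC(COc1ccc(C(=O)OC)cc1OC)OCC | intermediate
4 | methyl 3-ethoxy-7-methoxy-2,3-dihydrobenzofuran-5-carboxylate (racemic, not isolated) | CCOC1COc2c(OC)cc(C(=O)OC)cc21 | intermediate
5 | methyl 7-methoxybenzofuran-5-carboxylate | COC(=O)c1cc(OC)c2occc2c1 | intermediate
6 | 3,4,5-trimethoxyphenol | COc1cc(O)cc(OC)c1OC | starting material
7 | 3,4,5-trimethoxyphenyl trifluoromethanesulfonate | COc1cc(OS(=O)(=O)C(F)(F)F)cc(OC)c1OC | intermediate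
8 | nitromethane | C[N+](=O)[O-] | starting material
9 | methyl (2R,3S)-7-methoxy-3-(nitromethyl)-2-(3,4,5-trimethoxyphenyl)-2,3-dihydrobenzofuran-5-carboxylate (trans) | COc1cc([C@@H]2Oc3c(OC)cc(C(=O)OC)cc3[C@H]2C[N+](=O)[O-])cc(OC)c1OC | intermediate
10 | methyl (2R,3S)-3-[(hydroxyimino)(nitro)methyl]-7-methoxy-2-(3,4,5-trimethoxyphenyl)-2,3-dihydrobenzofuran-5-carboxylate (nitrolic acid, not isolated) | COc1cc([C@@H]2Oc3c(OC)cc(C(=O)OC)cc3[C@H]2C(=NO)[N+](=O)[O-])cc(OC)c1OC | intermediate
11 | (2R,3R)-7-methoxy-5-(methoxycarbonyl)-2-(3,4,5-trimethoxyphenyl)-2,3-dihydrobenzofuran-3-carboxylic acid (trans) | COc1cc([C@@H]2Oc3c(OC)cc(C(=O)OC)cc3[C@H]2C(=O)O)cc(OC)c1OC | intermediate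
12 | [(2R,3S)-7-methoxy-2-(3,4,5-trimethoxyphenyl)-2,3-dihydrobenzofuran-3,5-diyl]dimethanol (trans) | COc1cc([C@@H]2Oc3c(OC)cc(CO)cc3[C@H]2CO)cc(OC)c1OC | intermediate
13 | (2R,3S)-3-(hydroxymethyl)-7-methoxy-2-(3,4,5-trimethoxyphenyl)-2,3-dihydrobenzofuran-5-carbaldehyde (not isolated) | COc1cc([C@@H]2Oc3c(OC)cc(C=O)cc3[C@H]2CO)cc(OC)c1OC | intermediate
14 | methyl (E)-3-[(2R,3S)-3-(hydroxymethyl)-7-methoxy-2-(3,4,5-trimethoxyphenyl)-2,3-dihydrobenzofuran-5-yl]prop-2-enoate | COc1cc([C@@H]2Oc3c(OC)cc(/C=C/C(=O)OC)cc3[C@H]2CO)cc(OC)c1OC | intermediate
15 | (7R,8S,7'E)-3,4,5,5'-tetramethoxy-4',7-epoxy-8,3'-neolign-7'-ene-9,9'-diol | COc1cc([C@@H]2Oc3c(OC)cc(/C=C/CO)cc3[C@H]2CO)cc(OC)c1OC | target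

## Step count and risk

Total steps: 8 (steps 1 to 8).
Longest linear sequence: 7 steps (steps 1, 2, 4, 5, 6, 7, 8, from 1 to 15). The second branch (step 3) is one step.

**Step 4 (key step, the one step beyond known chemistry).**
- What may go wrong: the most likely failure is rearomatisation, where base removes C7–H from the η3-benzyl palladium faster than the nitronate attacks C8, so the sequence ends as a formal C–H arylation. Also possible are direct coupling of the aryl palladium with the nitronate, nitronate coordination that shuts down the cationic insertion, and poor facial selectivity on a flat heteroarene that binds less well than dihydrofuran.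
- Fallback (known chemistry), from 5 back to 12:
  - Iridium-catalysed C–H borylation of 5 at C7 ([Ir(OMe)(cod)]2, 4,4'-di-tert-butyl-2,2'-bipyridine, B2pin2, THF, 60 °C) would give methyl 7-methoxy-2-(4,4,5,5-tetramethyl-1,3,2-dioxaborolan-2-yl)benzofuran-5-carboxylate F1.
  - Oxidation (NaBO3·4H2O, THF/H2O) would give the lactone methyl 7-methoxy-2-oxo-2,3-dihydrobenzofuran-5-carboxylate F2.
  - Methanolysis (MeOH, cat. H2SO4) would open the lactone to methyl 4-hydroxy-3-methoxy-5-(2-methoxy-2-oxoethyl)benzoate F3.
  - O-Alkylation with 3,4,5-trimethoxybenzyl bromide (K2CO3, DMF) would give methyl 3-methoxy-5-(2-methoxy-2-oxoethyl)-4-[(3,4,5-trimethoxybenzyl)oxy]benzoate F4.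
  - Diazo transfer (4-acetamidobenzenesulfonyl azide, DBU, MeCN) would give methyl 3-(1-diazo-2-methoxy-2-oxoethyl)-5-methoxy-4-[(3,4,5-trimethoxybenzyl)oxy]benzoate F5.
  - Rh2(S-PTTL)4 (dirhodium tetrakis[N-phthaloyl-(S)-tert-leucinate], divalent rhodium; toluene, −60 °C) should effect enantioselective 1,5-insertion of the carbene into the benzylic ether C7–H to give the cis diester dimethyl (2R,3S)-7-methoxy-2-(3,4,5-trimethoxyphenyl)-2,3-dihydrobenzofuran-3,5-dicarboxylate F6.
  - NaOMe in MeOH added to the same flask would epimerise C8 to the trans diester dimethyl (2R,3R)-7-methoxy-2-(3,4,5-trimethoxyphenyl)-2,3-dihydrobenzofuran-3,5-dicarboxylate F7, and LiAlH4 (THF) would reduce both esters of F7 to 12.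

**Step 2.**
- What may go wrong: sluggish electrophilic ring closure on the ester-deactivated ring, with intermolecular condensation and oligomerisation of the oxocarbenium ion or liberated aldehyde taking over.
- Fallback, from 1 back to 5: ortho-iodination of 1 (N-iodosuccinimide, cat. CF3CO2H, MeCN) would give methyl 4-hydroxy-3-iodo-5-methoxybenzoate F8. Sonogashira coupling with trimethylsilylacetylene and cyclisation in the same flask (PdCl2(PPh3)2, CuI, Et3N, DMF, 70 °C) would give methyl 7-methoxy-2-(trimethylsilyl)benzofuran-5-carboxylate F9. Protodesilylation (Bu4NF, THF) would return 5.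

**Step 5.**
- What may go wrong: electrophilic nitrosation of the electron-rich ring A, diversion of the nitrile oxide intermediate into dimerisation, or stalling at the hydroxamic acid stage.
- Fallback, from 9 back to 12: nitronate formation (NaOMe, MeOH, 0 °C) and a reductive Nef reaction with buffered aqueous TiCl3/NH4OAc would give methyl (2R,3R)-3-formyl-7-methoxy-2-(3,4,5-trimethoxyphenyl)-2,3-dihydrobenzofuran-5-carboxylate F10. Used crude and reduced at once (NaBH4, MeOH, 0 °C), it would give methyl (2R,3S)-3-(hydroxymethyl)-7-methoxy-2-(3,4,5-trimethoxyphenyl)-2,3-dihydrobenzofuran-5-carboxylate F11. LiAlH4 as in step 6 would convert F11 into 12.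

**Step 7.**
- What may go wrong: incomplete heterogeneous oxidation, or consumption of the ylide at the oxidant surface, so that aldehyde formation and olefination fall out of step and mixtures result.
- Fallback, from 12 to 15: oxidation with MnO2 alone (CH2Cl2) and isolation of 13. A Wittig reaction with Ph3P=CHCHO (toluene, 80 °C) would give (E)-3-[(2R,3S)-3-(hydroxymethyl)-7-methoxy-2-(3,4,5-trimethoxyphenyl)-2,3-dihydrobenzofuran-5-yl]prop-2-enal F12. A Luche reduction (NaBH4, CeCl3·7H2O, MeOH, 0 °C) would give 15 directly, by-passing 14 and step 8.

## Further compounds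

F1 | step 4 | methyl 7-methoxy-2-(4,4,5,5-tetramethyl-1,3,2-dioxaborolan-2-yl)benzofuran-5-carboxylate | COC(=O)c1cc(OC)c2oc(B3OC(C)(C)C(C)(C)O3)cc2c1
F2 | step 4 | methyl 7-methoxy-2-oxo-2,3-dihydrobenzofuran-5-carboxylate | COC(=O)c1cc(OC)c2OC(=O)Cc2c1
F3 | step 4 | methyl 4-hydroxy-3-methoxy-5-(2-methoxy-2-oxoethyl)benzoate | COC(=O)Cc1cc(C(=O)OC)cc(OC)c1O
F4 | step 4 | methyl 3-methoxy-5-(2-methoxy-2-oxoethyl)-4-[(3,4,5-trimethoxybenzyl)oxy]benzoate | COC(=O)Cc1cc(C(=O)OC)cc(OC)c1OCc1cc(OC)c(OC)c(OC)c1
F5 | step 4 | methyl 3-(1-diazo-2-methoxy-2-oxoethyl)-5-methoxy-4-[(3,4,5-trimethoxybenzyl)oxy]benzoate | COC(=O)C(=[N+]=[N-])c1cc(C(=O)OC)cc(OC)c1OCc1cc(OC)c(OC)c(OC)c1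
F6 | step 4 | dimethyl (2R,3S)-7-methoxy-2-(3,4,5-trimethoxyphenyl)-2,3-dihydrobenzofuran-3,5-dicarboxylate (cis) | COc1cc([C@@H]2Oc3c(OC)cc(C(=O)OC)cc3[C@@H]2C(=O)OC)cc(OC)c1OC
F7 | step 4 | dimethyl (2R,3R)-7-methoxy-2-(3,4,5-trimethoxyphenyl)-2,3-dihydrobenzofuran-3,5-dicarboxylate (trans) | COc1cc([C@@H]2Oc3c(OC)cc(C(=O)OC)cc3[C@H]2C(=O)OC)cc(OC)c1OC
F8 | step 2 | methyl 4-hydroxy-3-iodo-5-methoxybenzoate | COC(=O)c1cc(I)c(O)c(OC)c1
F9 | step 2 | methyl 7-methoxy-2-(trimethylsilyl)benzofuran-5-carboxylate | COC(=O)c1cc(OC)c2oc([Si](C)(C)C)cc2c1
F10 | step 5 | methyl (2R,3R)-3-formyl-7-methoxy-2-(3,4,5-trimethoxyphenyl)-2,3-dihydrobenzofuran-5-carboxylate | COc1cc([C@@H]2Oc3c(OC)cc(C(=O)OC)cc3[C@H]2C=O)cc(OC)c1OC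
F11 | step 5 | methyl (2R,3S)-3-(hydroxymethyl)-7-methoxy-2-(3,4,5-trimethoxyphenyl)-2,3-dihydrobenzofuran-5-carboxylate | COc1cc([C@@H]2Oc3c(OC)cc(C(=O)OC)cc3[C@H]2CO)cc(OC)c1OC
F12 | step 7 | (E)-3-[(2R,3S)-3-(hydroxymethyl)-7-methoxy-2-(3,4,5-trimethoxyphenyl)-2,3-dihydrobenzofuran-5-yl]prop-2-enal | COc1cc([C@@H]2Oc3c(OC)cc(/C=C/C=O)cc3[C@H]2CO)cc(OC)c1OC
A1 | alternative 1 | methyl 3-[diisopropyl({trans-5-(1-methoxyvinyl)-2-(3,4,5-trimethoxyphenyl)-2,3-dihydrofuran-3-yl}methoxy)silyl]prop-2-ynoate, C7 and C8 as in the target | COc1cc([C@@H]2OC(C(OC)=C)=C[C@H]2CO[Si](C(C)C)(C(C)C)C#CC(=O)OC)cc(OC)c1OC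
A2 | alternative 1 | silicon-bridged dihydrobenzofuran: ring B complete, CO2Me on C1', Si(iPr)2 on C2' bridged through oxygen to C9, OMe on C5', C7 and C8 as in the target | COc1cc([C@@H]2Oc3c(OC)cc(C(=O)OC)c4c3[C@H]2CO[Si]4(C(C)C)C(C)C)cc(OC)c1OC
A3 | alternative 2 | methyl 2-{5-bromo-3-methoxy-2-[(3,4,5-trimethoxybenzyl)oxy]phenyl}-2-diazoacetate | COC(=O)C(=[N+]=[N-])c1cc(Br)cc(OC)c1OCc1cc(OC)c(OC)c(OC)c1
A4 | alternative 2 | methyl trans-5-bromo-7-methoxy-2-(3,4,5-trimethoxyphenyl)-2,3-dihydrobenzofuran-3-carboxylate, target configuration at C7 and C8 | COc1cc([C@@H]2Oc3c(OC)cc(Br)cc3[C@H]2C(=O)OC)cc(OC)c1OC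
A5 | alternative 3 | 4-bromo-2-[2-(tert-butyldimethylsilyloxy)-1-(4-methylphenylsulfonyl)ethyl]-6-methoxyphenol (racemic) | COc1cc(Br)cc(C(CO[Si](C)(C)C(C)(C)C)S(=O)(=O)c2ccc(C)cc2)c1O
A6 | alternative 3 | (2R,5R)-2,5-dimethyl-1-(3,4,5-trimethoxybenzyl)thiolan-1-ium trifluoromethanesulfonate (the antipode if the sense of induction requires it) | C[C@@H]1CC[C@@H](C)[S+]1Cc1cc(OC)c(OC)c(OC)c1.[O-]S(=O)(=O)C(F)(F)F
A7 | alternative 3 | trans-5-bromo-3-(tert-butyldimethylsilyloxymethyl)-7-methoxy-2-(3,4,5-trimethoxyphenyl)-2,3-dihydrobenzofuran, target configuration | COc1cc([C@@H]2Oc3c(OC)cc(Br)cc3[C@H]2CO[Si](C)(C)C(C)(C)C)cc(OC)c1OC
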